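**Plan**
- Retrosynthesis: the three benzyl ethers come off last. Ring C is cut at C4–C4a (acylation of ring A by a carboxylic acid) and then at O1–C2 (vinylic substitution of an enol tosylate by 3-(benzyloxy)phenol). The C2–C3 and C3–C1' bonds go back to a ring B benzaldehyde and ethyl diazoacetate, and the 1,1-dimethylallyl group goes back to a 4-O-prenyl ether.
- Forward: ring B is dressed on 2,3,4-trihydroxybenzaldehyde (prenylation, benzylation, Claisen shift to C5, methylation). The aldehyde is homologated with aryl shift to the 2-aryl-3-hydroxyacrylate, ring A is attached through O1, and ring C closes last.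
- Enabling feature: C4a of ring A is para to the C7 oxygen and ortho to O1, the most nucleophilic carbon of a resorcinol diether, so the C4 acyl carbon held on the O1–C2=C3 tether can be bonded to it.
- Stereochemistry: the target has no stereocentre. The only stereo-element on the way, the C2=C3 geometry of the acrylate, is equilibrated during the ring closure.

Key step: step 9

Remark: compounds 14, 16 and 17 are drawn as the (E) isomers expected on thermodynamic grounds; any (Z) isomer formed alongside can be carried through, since step 9 equilibrates the geometry.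

**Step 1**
Reactants: 1 2,3,4-trihydroxybenzaldehyde; 2 prenyl bromide
Product: 3 2,3-dihydroxy-4-[(3-methylbut-2-en-1-yl)oxy]benzaldehyde
Conditions: NaHCO3, DMF, 40 °C
Reagents that add atoms: prenyl bromide, CC(C)=CCBr
Why: Williamson etherification; the 4-OH, para to the formyl group, is the most acidic and is not held in the hydrogen bond that ties up the 2-OH, so a weak base and one equivalent of the allylic bromide should alkylate it selectively.

**Step 2**
Reactants: 3 2,3-dihydroxy-4-[(3-methylbut-2-en-1-yl)oxy]benzaldehyde; 4 benzyl bromide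
Product: 5 2,3-bis(benzyloxy)-4-[(3-methylbut-2-en-1-yl)oxy]benzaldehyde
Conditions: BnBr, K2CO3, DMF, 50 °C, under N2
Reagents that add atoms: benzyl bromide, BrCc1ccccc1
Why: Double Williamson etherification under stronger carbonate conditions caps both remaining hydroxyls, the hydrogen-bonded 2-OH included; benzyl is chosen because it survives the later steps and can be removed at the end without hydrogen.

**Step 3**
Reactants: 5 2,3-bis(benzyloxy)-4-[(3-methylbut-2-en-1-yl)oxy]benzaldehyde
Product: 7 2,3-bis(benzyloxy)-4-hydroxy-5-(2-methylbut-3-en-2-yl)benzaldehyde, via ortho-dienone 6 (not isolated)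
Conditions: EtOH–H2O (4:1), sealed tube, 130 °C
Reagents that add atoms: none
Why: Aromatic Claisen rearrangement ([3,3]-sigmatropic shift): only C5 is a free ortho carbon (C3 carries OBn), so the prenyl ether delivers its tertiary terminus there and the dienone tautomerises to the phenol, while the aqueous medium accelerates the shift enough to run it below the temperature at which the ortho-allylphenol would cyclise or rearrange further.

**Step 4**
Reactants: 7 2,3-bis(benzyloxy)-4-hydroxy-5-(2-methylbut-3-en-2-yl)benzaldehyde; 8 iodomethane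
Product: 9 2,3-bis(benzyloxy)-4-methoxy-5-(2-methylbut-3-en-2-yl)benzaldehyde
Conditions: MeI, K2CO3, DMF, 40 °C
Reagents that add atoms: iodomethane, CI
Why: Williamson O-methylation of a phenoxide made acidic by the para formyl group; methyl iodide is small enough to reach the oxygen flanked by OBn and the tertiary alkyl group.

**Step 5**
Reactants: 9 2,3-bis(benzyloxy)-4-methoxy-5-(2-methylbut-3-en-2-yl)benzaldehyde; 10 ethyl diazoacetate
Product: 12 ethyl (Z)-2-[2,3-bis(benzyloxy)-4-methoxy-5-(2-methylbut-3-en-2-yl)phenyl]-3-hydroxyprop-2-enoate, via formyl ester tautomer 11 (not isolated)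
Conditions: HBF4·OEt2 (10 mol%), CH2Cl2, −78 °C, slow addition of the diazoester
Reagents that add atoms: ethyl diazoacetate, CCOC(=O)C=[N+]=[N-]
Why: Acid-catalysed addition of the diazoester to the aldehyde, then loss of N2 with 1,2-aryl shift (Büchner–Curtius–Schlotterbeck-type homologation in its aryl-migration mode), the preferred course for electron-rich benzaldehydes, should give the formylarylacetate as its hydrogen-bonded enol, while catalytic acid at low temperature leaves the vinyl group and the benzyl ethers alone.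

**Step 6**
Reactants: 12 ethyl (Z)-2-[2,3-bis(benzyloxy)-4-methoxy-5-(2-methylbut-3-en-2-yl)phenyl]-3-hydroxyprop-2-enoate; 13 p-toluenesulfonyl chloride
Product: 14 ethyl (E)-2-[2,3-bis(benzyloxy)-4-methoxy-5-(2-methylbut-3-en-2-yl)phenyl]-3-[(4-methylbenzenesulfonyl)oxy]prop-2-enoate
Conditions: TsCl, N-methylimidazole, Et3N, MeCN, 0 °C
Reagents that add atoms: p-toluenesulfonyl chloride, Cc1ccc(S(=O)(=O)Cl)cc1
Why: O-Sulfonylation of the enol through the N-tosylimidazolium salt (enol tosylate formation) turns C3 into an electrophilic vinylic carbon; the non-chelating amine base should favour the (E) isomer, though either isomer serves in the next step.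

**Step 7**
Reactants: 14 ethyl (E)-2-[2,3-bis(benzyloxy)-4-methoxy-5-(2-methylbut-3-en-2-yl)phenyl]-3-[(4-methylbenzenesulfonyl)oxy]prop-2-enoate; 15 3-(benzyloxy)phenol
Product: 16 ethyl (E)-3-[3-(benzyloxy)phenoxy]-2-[2,3-bis(benzyloxy)-4-methoxy-5-(2-methylbut-3-en-2-yl)phenyl]prop-2-enoate
Conditions: K2CO3, DMF, 50 °C
Reagents that add atoms: 3-(benzyloxy)phenol, Oc1cccc(OCc2ccccc2)c1
Why: Nucleophilic vinylic substitution (addition–elimination) of the β-tosyloxy acrylate by the phenoxide, the reaction by which phenoxides displace halide or sulfonate from β-activated acrylates; the ester- and aryl-stabilised carbanion lets the product settle as the more stable (E)-enol ether.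

**Step 8**
Reactants: 16 ethyl (E)-3-[3-(benzyloxy)phenoxy]-2-[2,3-bis(benzyloxy)-4-methoxy-5-(2-methylbut-3-en-2-yl)phenyl]prop-2-enoate
Product: 17 (E)-3-[3-(benzyloxy)phenoxy]-2-[2,3-bis(benzyloxy)-4-methoxy-5-(2-methylbut-3-en-2-yl)phenyl]prop-2-enoic acid
Conditions: LiOH·H2O, THF–H2O (3:1), 40 °C; then 1 M HCl to pH 3
Reagents that add atoms: lithium hydroxide, [Li+].[OH-]
Why: Saponification (acyl–oxygen ester hydrolysis) in an alcohol-free medium, so that no alkoxide can exchange with the aryloxy group at C3; the benzyl ethers, the enol ether and the alkene are inert to aqueous hydroxide.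

**Step 9**
Reactants: 17 (E)-3-[3-(benzyloxy)phenoxy]-2-[2,3-bis(benzyloxy)-4-methoxy-5-(2-methylbut-3-en-2-yl)phenyl]prop-2-enoic acid
Product: 20 7-(benzyloxy)-3-[2,3-bis(benzyloxy)-4-methoxy-5-(2-methylbut-3-en-2-yl)phenyl]-4H-chromen-4-one, via E mixed trifluoroacetic anhydride 18 (not isolated), via Z mixed trifluoroacetic anhydride 19 (not isolated)
Conditions: (CF3CO)2O (2 equiv), CH2Cl2, 0 °C to rt
Reagents that add atoms: none
Why: Intramolecular Friedel–Crafts acylation: the acid and the anhydride give mixed anhydride 18, whose ionisation, helped by the trifluoroacetic acid set free, leads to an acylium ion that is also an O1=C2 oxocarbenium–ketene, so the C2=C3 bond loses double-bond character and the (E) form passes into the (Z) form 19 with the acyl carbon facing ring A. C4a then attacks the acyl carbon in an electrophilic aromatic substitution and loss of the proton restores aromaticity. The closest known reactions are the acid-mediated cyclisation of 3-aryloxyacrylic acids to chromones and the mixed-anhydride cyclisation of 3-aryloxypropanoic acids to chromanones. The pyranone ring closes in a 6-exo mode (exo-trig at the anhydride carbonyl, exo-dig if the free acylium ion reacts), and no stereocentre is formed. The step needs attack at the ring A carbon para to the benzyloxy group and not at the carbon between the two oxygens, which is hindered on both sides and has no para donor. It also needs the vinyl group and the benzyl ethers to survive, which should hold because no acid stronger than trifluoroacetic acid is present and the temperature stays at or below ambient.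

**Step 10**
Reactants: 20 7-(benzyloxy)-3-[2,3-bis(benzyloxy)-4-methoxy-5-(2-methylbut-3-en-2-yl)phenyl]-4H-chromen-4-one
Product: 21 3-[2,3-dihydroxy-4-methoxy-5-(2-methylbut-3-en-2-yl)phenyl]-7-hydroxy-4H-chromen-4-one
Conditions: BCl3 (1 M in CH2Cl2), pentamethylbenzene, CH2Cl2, −78 °C; then MeOH
Reagents that add atoms: none
Why: Lewis acid debenzylation with BCl3 in the presence of the non-basic cation scavenger pentamethylbenzene: at −78 °C the three aryl benzyl ethers should be cleaved, the benzyl cations are taken up by the scavenger and not by the arene rings or the alkene, and the methyl ether is too slow to react.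

**Compound list**
1 | 2,3,4-trihydroxybenzaldehyde | O=Cc1ccc(O)c(O)c1O | starting material
2 | prenyl bromide (1-bromo-3-methylbut-2-ene) | CC(C)=CCBr | starting material
3 | 2,3-dihydroxy-4-[(3-methylbut-2-en-1-yl)oxy]benzaldehyde | O=Cc1ccc(OCC=C(C)C)c(O)c1O | intermediate
4 | benzyl bromide | BrCc1ccccc1 | starting material
5 | 2,3-bis(benzyloxy)-4-[(3-methylbut-2-en-1-yl)oxy]benzaldehyde | O=Cc1ccc(OCC=C(C)C)c(OCc2ccccc2)c1OCc1ccccc1 | intermediate
6 | 5,6-bis(benzyloxy)-3-(2-methylbut-3-en-2-yl)-4-oxocyclohexa-1,5-diene-1-carbaldehyde (racemic ortho-dienone, not isolated) | O=CC1=CC(C(C)(C)C=C)C(=O)C(OCc2ccccc2)=C1OCc1ccccc1 | intermediate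
7 | 2,3-bis(benzyloxy)-4-hydroxy-5-(2-methylbut-3-en-2-yl)benzaldehyde | O=Cc1cc(C(C)(C)C=C)c(O)c(OCc2ccccc2)c1OCc1ccccc1 | intermediate
8 | iodomethane | CI | starting material
9 | 2,3-bis(benzyloxy)-4-methoxy-5-(2-methylbut-3-en-2-yl)benzaldehyde | O=Cc1cc(C(C)(C)C=C)c(OC)c(OCc2ccccc2)c1OCc1ccccc1 | intermediate
10 | ethyl diazoacetate | CCOC(=O)C=[N+]=[N-] | starting material
11 | ethyl 2-[2,3-bis(benzyloxy)-4-methoxy-5-(2-methylbut-3-en-2-yl)phenyl]-3-oxopropanoate (racemic formyl tautomer, not isolated) | CCOC(=O)C(C=O)c1cc(C(C)(C)C=C)c(OC)c(OCc2ccccc2)c1OCc1ccccc1 | intermediate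
12 | ethyl (Z)-2-[2,3-bis(benzyloxy)-4-methoxy-5-(2-methylbut-3-en-2-yl)phenyl]-3-hydroxyprop-2-enoate | CCOC(=O)/C(c1cc(C(C)(C)C=C)c(OC)c(OCc2ccccc2)c1OCc1ccccc1)=C\O | intermediate
13 | p-toluenesulfonyl chloride | Cc1ccc(S(=O)(=O)Cl)cc1 | starting material
14 | ethyl (E)-2-[2,3-bis(benzyloxy)-4-methoxy-5-(2-methylbut-3-en-2-yl)phenyl]-3-[(4-methylbenzenesulfonyl)oxy]prop-2-enoate | CCOC(=O)/C(c1cc(C(C)(C)C=C)c(OC)c(OCc2ccccc2)c1OCc1ccccc1)=C/OS(=O)(=O)c1ccc(C)cc1 | intermediate
15 | 3-(benzyloxy)phenol | Oc1cccc(OCc2ccccc2)c1 | starting material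
16 | ethyl (E)-3-[3-(benzyloxy)phenoxy]-2-[2,3-bis(benzyloxy)-4-methoxy-5-(2-methylbut-3-en-2-yl)phenyl]prop-2-enoate | CCOC(=O)/C(c1cc(C(C)(C)C=C)c(OC)c(OCc2ccccc2)c1OCc1ccccc1)=C/Oc1cccc(OCc2ccccc2)c1 | intermediate
17 | (E)-3-[3-(benzyloxy)phenoxy]-2-[2,3-bis(benzyloxy)-4-methoxy-5-(2-methylbut-3-en-2-yl)phenyl]prop-2-enoic acid | O=C(O)/C(c1cc(C(C)(C)C=C)c(OC)c(OCc2ccccc2)c1OCc1ccccc1)=C/Oc1cccc(OCc2ccccc2)c1 | intermediate
18 | (E)-3-[3-(benzyloxy)phenoxy]-2-[2,3-bis(benzyloxy)-4-methoxy-5-(2-methylbut-3-en-2-yl)phenyl]prop-2-enoic trifluoroacetic anhydride (not isolated) | O=C(OC(=O)C(F)(F)F)/C(c1cc(C(C)(C)C=C)c(OC)c(OCc2ccccc2)c1OCc1ccccc1)=C/Oc1cccc(OCc2ccccc2)c1 | intermediate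
19 | (Z)-3-[3-(benzyloxy)phenoxy]-2-[2,3-bis(benzyloxy)-4-methoxy-5-(2-methylbut-3-en-2-yl)phenyl]prop-2-enoic trifluoroacetic anhydride (not isolated) | O=C(OC(=O)C(F)(F)F)/C(c1cc(C(C)(C)C=C)c(OC)c(OCc2ccccc2)c1OCc1ccccc1)=C\Oc1cccc(OCc2ccccc2)c1 | intermediate
20 | 7-(benzyloxy)-3-[2,3-bis(benzyloxy)-4-methoxy-5-(2-methylbut-3-en-2-yl)phenyl]-4H-chromen-4-one | C=CC(C)(C)c1cc(-c2coc3cc(OCc4ccccc4)ccc3c2=O)c(OCc2ccccc2)c(OCc2ccccc2)c1OC | intermediate
21 | 3-[2,3-dihydroxy-4-methoxy-5-(2-methylbut-3-en-2-yl)phenyl]-7-hydroxy-4H-chromen-4-one | C=CC(C)(C)c1cc(-c2coc3cc(O)ccc3c2=O)c(O)c(O)c1OC | target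

**Step count**
Total: 10 steps. Longest linear sequence: 10 steps (from 1 to 21).

**Steps most likely to fail**

Step 9. The C2=C3 geometry may fail to equilibrate under the mild activation. The activated acyl group could then be diverted to the neighbouring 2'-benzyloxy oxygen (lactonisation with loss of benzyl), or the acid generated could slowly attack the vinyl group. The fallback sets the reactive geometry before activation and does not rely on equilibration in the flask. It sets out from 16 and returns at 20. Ester 16 is irradiated at 365 nm in MeCN; β-alkoxyacrylates of this kind are known to undergo E/Z photoisomerisation. From the photostationary mixture ethyl (Z)-3-[3-(benzyloxy)phenoxy]-2-[2,3-bis(benzyloxy)-4-methoxy-5-(2-methylbut-3-en-2-yl)phenyl]prop-2-enoate F1 is separated, and recovered 16 is irradiated again. Saponification of F1 with LiOH·H2O in THF–H2O should give (Z)-3-[3-(benzyloxy)phenoxy]-2-[2,3-bis(benzyloxy)-4-methoxy-5-(2-methylbut-3-en-2-yl)phenyl]prop-2-enoic acid F2, in which the carboxyl group already faces ring A. Brief treatment of F2 with (CF3CO)2O in CH2Cl2 at 0 °C should then close ring C directly to 20.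

Step 3. At the temperature needed for the sigmatropic shift, the freshly formed ortho-(1,1-dimethylallyl)phenol may react on by cyclisation onto the alkene, by the abnormal Claisen pathway or by loss of the allyl group. The fallback intercepts the phenol as it forms. It sets out from 5 and returns at 9. Ether 5 is heated in N,N-diethylaniline with butanoic anhydride at 190 °C, so that the rearranged phenol is acylated at once to 2,3-bis(benzyloxy)-4-formyl-6-(2-methylbut-3-en-2-yl)phenyl butanoate F3. Treatment of F3 with K2CO3 in MeOH and then MeI in the same flask should release the phenoxide of 7 and methylate it to 9.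

Step 5. In the diazonium intermediate, hydride may migrate in place of the aryl group (leading to the β-keto ester), or the acid catalyst may erode the substrate. The fallback builds the same enol by classical carbanion chemistry. It sets out from 9 and returns at 12. Knoevenagel-type condensation of 9 with methyl (methylthio)methyl sulfoxide (benzyltrimethylammonium hydroxide, THF, reflux) should give 1-(methylsulfinyl)-1-(methylthio)-2-[2,3-bis(benzyloxy)-4-methoxy-5-(2-methylbut-3-en-2-yl)phenyl]ethene F4. Ethanolysis of F4 with HCl in EtOH at room temperature should give ethyl 2-[2,3-bis(benzyloxy)-4-methoxy-5-(2-methylbut-3-en-2-yl)phenyl]acetate F5. Crossed Claisen formylation of F5 with ethyl formate and NaH in THF should then give 12.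

**Further compounds**
F1 | step 9 | ethyl (Z)-3-[3-(benzyloxy)phenoxy]-2-[2,3-bis(benzyloxy)-4-methoxy-5-(2-methylbut-3-en-2-yl)phenyl]prop-2-enoate | CCOC(=O)/C(c1cc(C(C)(C)C=C)c(OC)c(OCc2ccccc2)c1OCc1ccccc1)=C\Oc1cccc(OCc2ccccc2)c1
F2 | step 9 | (Z)-3-[3-(benzyloxy)phenoxy]-2-[2,3-bis(benzyloxy)-4-methoxy-5-(2-methylbut-3-en-2-yl)phenyl]prop-2-enoic acid | O=C(O)/C(c1cc(C(C)(C)C=C)c(OC)c(OCc2ccccc2)c1OCc1ccccc1)=C\Oc1cccc(OCc2ccccc2)c1
F3 | step 3 | 2,3-bis(benzyloxy)-4-formyl-6-(2-methylbut-3-en-2-yl)phenyl butanoate | CCCC(=O)Oc1c(C(C)(C)C=C)cc(C=O)c(OCc2ccccc2)c1OCc1ccccc1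
F4 | step 5 | 1-(methylsulfinyl)-1-(methylthio)-2-[2,3-bis(benzyloxy)-4-methoxy-5-(2-methylbut-3-en-2-yl)phenyl]ethene (alkene isomers, racemic at sulfur) | CSC(=Cc1cc(C(C)(C)C=C)c(OC)c(OCc2ccccc2)c1OCc1ccccc1)S(C)=O
F5 | step 5 | ethyl 2-[2,3-bis(benzyloxy)-4-methoxy-5-(2-methylbut-3-en-2-yl)phenyl]acetate | CCOC(=O)Cc1cc(C(C)(C)C=C)c(OC)c(OCc2ccccc2)c1OCc1ccccc1
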